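The data are calculated from invented constants; scatter was added.

The constants of this chemistry are not given, so I read them from the earlier runs.

common to all: first end groups 0.083 M
- south-west: second end groups 0.0789 M; third end groups 0.083 M; run made earlier
- east: second end groups 0.039 M; third end groups 0.083 M; run made earlier
- south-east: second end groups 0.059 M; third end groups 0.083 M; run made earlier
- violet: second end groups 0.0789 M (fed, over 4.0 d); third end groups 0.0830 M; all else is in the flask from the start; the feed brings no volume worth counting; time 6.0 d
- teal: second end groups 0.0789 M (in portions, 4, over 4.0 d); third end groups 0.0830 M; first portion at the start, last at 4.0 d; time 6.0 d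
- ochre: second end groups 0.0789 M; third end groups 0.0830 M (fed, over 25 h); all else is in the flask from the start; the feed brings no volume worth counting; time 6.0 d
- green: second end groups 0.0789 M; third end groups 0.0830 M (fed, over 4.0 d); all else is in the flask from the start; the feed brings no volume worth counting; time 6.0 d
- amber: second end groups 0.0789 M; third end groups 0.0830 M; everything together at the start; time 6.0 d

| run | time / d | links / % | over-reaction product / % |
|---|---|---|---|
| south-west | 0.500 | 46.8 | 9.7 |
| south-west | 1.04 | 37.1 | 20.8 |
| south-west | 2.50 | 18.6 | 41.5 |
| south-west | 6.00 | 5.6 | 55.0 |
| east | 0.833 | 19.5 | 6.3 |
| east | 2.00 | 13.9 | 19.1 |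
| east | 4.00 | 3.9 | 25.3 |
| east | 6.00 | 2.2 | 30.0 |
| south-east | 0.500 | 37.0 | 9.4 |
| south-east | 1.04 | 29.2 | 18.2 |
| south-east | 2.50 | 13.0 | 32.8 |
| south-east | 6.00 | 3.0 | 43.8 |

(scatter of a reading: 1 percentage point)



* which flask leads in share of links in links plus over-reaction product ("all alike" within 1.5 percentage points) (violet / teal / ochre / green / amber / all alike)
* share of links in links plus over-reaction product at the end, violet
* share of links in links plus over-reaction product at the end, teal
* share of links in links plus over-reaction product at the end, ochre
* share of links in links plus over-reaction product at the end, green
* share of links in links plus over-reaction product at the end, amber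

I keep my ledger on second end groups, the limiting reagent, with 0.0789 M charged against 0.083 M of first end groups. South-west has amber's recipe. Counting one second end group per link, its books at 6.00 d read: 0.00465 M standing as links, 0.0457 M as over-reaction product, and 0.0286 M in neither reading. So 63.7% of the charge reaches the links side. The unread entry drops out of the asked share, which counts links against links plus over-reaction product.

By 0.500 d nearly all of the sum read last stands in south-west, so I treat links as born when second end groups enter. After that I let a link wait until it turns into over-reaction product. South-west links fall from 46.8% to 18.6% between 0.500 d and 2.50 d. That reads as a first-order decay with 2.17 d as the link life, the average time a link lasts before it turns into over-reaction product. East reads 1.97 d.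

The final share is then the average, over the links born, of exp(−age / link life). In amber I count every link at the age 6.0 d, which gives 6.28%. I trust this above south-west's last reading, 9.24%, whose links of 5.6% carry a scatter of 1 percentage point. Ochre and green hold their second end groups from the start, so I expect about the same share there. Violet's feed gives 18.1%. Teal, with its portions counted equally, gives 19.8%, higher than violet and just past the margin of 1.5 points.

The forecast names teal, with violet 19%, teal 20%, ochre 8.5%, green 9% and amber 7.5%: “Teal narrowly leads, though violet is practically level”.

The flasks give violet 16.6%, teal 18.2%, ochre 5.51%, green 5.65% and amber 5.39%, with teal in the lead.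

    first end groups + second end groups → links (k = 5.08 L mol⁻¹ h⁻¹)
    second end groups + third end groups → links of the second sort (k = 2.45 L mol⁻¹ h⁻¹)
    second end groups → decomposed reagent (k = 0.00491 h⁻¹)
    links → over-reaction product (k = 0.0206 h⁻¹)

In teal at 1.55 d, second end groups have a half-life of 0.097 d by the step to links, far shorter than my link life of 2.17 d. Teal read at 10 d ages each link by a further 4.00 d, and dividing 18.2% by exp of that age over the link life gives 2.88%, where that flask stands at 2.52%.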